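## Retrosynthetic overview

1. Ring numbering: C1 carries the dienyl side chain, C4 the methyl, C8=C9 is the Z-alkene, C12 carries CO2H. The strategy rests on C12 of the 14-membered ring: it is α to the carboxyl carbon and linked to C1 through C13 and C14, so C12–C13 can be made last from a configurationally erased C12 radical and a C13 alkylnickel grown from a vinyl group on C1, the chiral catalyst setting 12R.
2. Target ⇐ carbinol (oxidation level) ⇐ macrocyclic N-methylanilide ⇐ seco α-bromo anilide with CH=CH2 on C1 (C12–C13 disconnection; the only ring, closed last).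
3. Seco chain ⇐ phenyl sulfone linchpin at C6: C5–C6 from a C1–C5 iodide, C6–C7 from a Z-allylic bromide that already holds C8=C9 through to the anilide.
4. C1–C5, C14 and the side chain ⇐ (R)-carvone. The side chain is lengthened on the ring (ene chlorination, allyl–allyl coupling, cross-metathesis) before any vinyl group exists. The ring is then cut between C=O and the α′-CH2: carvone C5 becomes C1, the α′-CH2 becomes the vinyl CH (C14), and C=O becomes C5. C4 is set by carboxyl-directed asymmetric hydrogenation.
5. The Z-C8=C9 unit ⇐ Wittig reaction of an α-silyloxy ketone with a non-stabilised ylide.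

Key step: step 19

Assumption: the ligand enantiomers written in steps 8 and 19 are taken to give 4R and 12R by analogy with simpler substrates; if a model run shows the opposite sense, the antipodal ligand is used and nothing else changes.

## Route

Step 1
Reactants: 1 (R)-(−)-carvone
Product: 2 (5R)-5-(3-chloroprop-1-en-2-yl)-2-methylcyclohex-2-en-1-one
Conditions: Ca(OCl)2, CO2 (solid), CH2Cl2/H2O, 0 °C
Reagents that add atoms: calcium hypochlorite, [Ca+2].[O-]Cl.[O-]Cl
Why: Ene-type allylic chlorination by HOCl formed in the flask attacks only the electron-rich 1,1-disubstituted isopropenyl alkene, not the enone alkene, and shifts the double bond to give the 2-(chloromethyl)vinyl group, leaving C5 untouched.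

Step 2
Reactants: 2 (5R)-5-(3-chloroprop-1-en-2-yl)-2-methylcyclohex-2-en-1-one; 3 2-allyl-4,4,5,5-tetramethyl-1,3,2-dioxaborolane
Product: 4 (5R)-5-(hexa-1,5-dien-2-yl)-2-methylcyclohex-2-en-1-one
Conditions: Pd2(dba)3 (2.5 mol %), 1,2-bis(diphenylphosphino)benzene (6 mol %), CsF, THF, 40 °C
Reagents that add atoms: none
Why: Palladium-catalysed allyl–allyl cross-coupling (oxidative addition of the allylic chloride to zerovalent palladium, transmetallation from the fluoride-activated allylboronate, reductive elimination) should give the 1,5-diene; both allyl units are symmetric, so only one constitution can form, and the ketone is inert to the boronate at this temperature.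

Step 3
Reactants: 4 (5R)-5-(hexa-1,5-dien-2-yl)-2-methylcyclohex-2-en-1-one; 5 2-methylbut-2-ene
Product: 6 (5R)-2-methyl-5-(6-methylhepta-1,5-dien-2-yl)cyclohex-2-en-1-one
Conditions: second-generation Grubbs catalyst (3 mol %), 5 (30 equiv), CH2Cl2, 40 °C, sealed tube
Reagents that add atoms: none
Why: Olefin cross-metathesis of the only monosubstituted alkene with excess 2-methylbut-2-ene installs the isopropylidene terminus, while the 1,1-disubstituted and enone alkenes are too hindered or electron-poor to take part.

Step 4
Reactants: 6 (5R)-2-methyl-5-(6-methylhepta-1,5-dien-2-yl)cyclohex-2-en-1-one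
Product: 8 (5S,6RS)-6-hydroxy-2-methyl-5-(6-methylhepta-1,5-dien-2-yl)cyclohex-2-en-1-one (C5 spatially unchanged, descriptor changes by priority only; both C6 epimers), via potassium dienolate 7 (not isolated)
Conditions: KN(SiMe3)2, THF, −78 °C; then 2-(phenylsulfonyl)-3-phenyloxaziridine, −78 °C; aqueous quench
Reagents that add atoms: 2-(phenylsulfonyl)-3-phenyloxaziridine, O=S(=O)(c1ccccc1)N1OC1c1ccccc1
Why: Kinetic deprotonation at the α′-CH2 gives the cross-conjugated enolate, which is hydroxylated by oxygen transfer from the N-sulfonyloxaziridine (enolate oxidation) without epoxidising the side-chain alkenes; the C6 configuration is irrelevant because C6 becomes sp2 in step 5.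

Step 5
Reactants: 8 (5S,6RS)-6-hydroxy-2-methyl-5-(6-methylhepta-1,5-dien-2-yl)cyclohex-2-en-1-one
Product: 9 methyl (2Z,5S)-5-formyl-2,10-dimethyl-6-methylideneundeca-2,9-dienoate
Conditions: Pb(OAc)4, MeOH/benzene (1:1), 0 °C; crude 9 taken directly into step 6
Reagents that add atoms: methanol, CO
Why: Criegee-type oxidative cleavage of the α-hydroxy ketone through its methanol hemiketal cuts the ring bond between the carbonyl carbon and the carbinol carbon, giving the methyl ester (Z-geometry inherited from the ring) and the aldehyde under near-neutral conditions that should not enolise the new α-stereocentre.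

Step 6
Reactants: 9 methyl (2Z,5S)-5-formyl-2,10-dimethyl-6-methylideneundeca-2,9-dienoate
Product: 10 methyl (2Z,5R)-5-ethenyl-2,10-dimethyl-6-methylideneundeca-2,9-dienoate
Conditions: Zn, CH2Br2, TiCl4, THF, 0 °C (reagent preformed); then 9 in CH2Cl2, 0 °C
Reagents that add atoms: dibromomethane, BrCBr
Why: Takai–Lombardo methylenation with the non-basic gem-dizinc/titanium reagent converts the aldehyde into the C13=C14 vinyl group without enolising the adjacent stereocentre (C1 of the target) and leaves the conjugated ester alone.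

Step 7
Reactants: 10 methyl (2Z,5R)-5-ethenyl-2,10-dimethyl-6-methylideneundeca-2,9-dienoate
Product: 11 (2Z,5R)-5-ethenyl-2,10-dimethyl-6-methylideneundeca-2,9-dienoic acid
Conditions: LiOH·H2O, THF/MeOH/H2O, 40 °C; then dilute HCl to pH 3
Reagents that add atoms: lithium hydroxide, [Li+].[OH-]
Why: Saponification of the methyl ester frees the carboxyl group needed to direct step 8; the stereocentre is not α to a carbonyl and the Z-enoate is stable to these conditions.

Step 8
Reactants: 11 (2Z,5R)-5-ethenyl-2,10-dimethyl-6-methylideneundeca-2,9-dienoic acid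
Product: 12 (2S,5R)-5-ethenyl-2,10-dimethyl-6-methylideneundec-9-enoic acid
Conditions: [Ir(cod)(L)]B[3,5-(CF3)2C6H3]4 (1 mol %), L = (Sa,S)-SIPHOX (spirobiindane phosphine–oxazoline), Et3N (0.5 equiv), H2 (6 atm), MeOH, 25 °C
Reagents that add atoms: none
Why: Carboxylate-directed iridium-catalysed asymmetric hydrogenation: the substrate binds the iridium hydride through its carboxylate, so only the conjugated C=C should be reduced, and the chiral ligand selects the face and sets the methyl stereocentre (2S in this acid, C4 = R in the ring numbering); the three non-coordinating alkenes are expected to survive.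

Step 9
Reactants: 12 (2S,5R)-5-ethenyl-2,10-dimethyl-6-methylideneundec-9-enoic acid
Product: 13 (2S,5R)-5-ethenyl-2,10-dimethyl-6-methylideneundec-9-en-1-ol
Conditions: LiAlH4, THF, 0 → 23 °C
Reagents that add atoms: none
Why: Hydride reduction of the carboxylic acid to the primary alcohol; isolated alkenes are inert to LiAlH4 and the carboxylate is not enolised, so the α-stereocentre is kept.

Step 10
Reactants: 13 (2S,5R)-5-ethenyl-2,10-dimethyl-6-methylideneundec-9-en-1-ol
Product: 14 (2S,5R)-5-ethenyl-1-iodo-2,10-dimethyl-6-methylideneundec-9-ene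
Conditions: I2, PPh3, imidazole, CH2Cl2, 0 °C
Reagents that add atoms: iodine, II
Why: Appel-type iodination of the primary alcohol by SN2 at the CH2 carbon, with no change at the neighbouring stereocentre.

Step 11
Reactants: 14 (2S,5R)-5-ethenyl-1-iodo-2,10-dimethyl-6-methylideneundec-9-ene; 15 methyl phenyl sulfone
Product: 17 {[(3S,6R)-6-ethenyl-3,11-dimethyl-7-methylidenedodec-10-en-1-yl]sulfonyl}benzene, via (phenylsulfonyl)methyllithium 16 (not isolated)
Conditions: 15 (3 equiv), n-BuLi (3 equiv), THF, −78 → 0 °C; then 14, HMPA, −78 → 23 °C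
Reagents that add atoms: none
Why: SN2 alkylation of lithiated methyl phenyl sulfone, used in excess to suppress dialkylation, by the primary iodide introduces C6 as the sulfone linchpin; the doubly allylic C1–H is far too weakly acidic to be touched.

Step 12
Reactants: 18 (4-carboxybutyl)triphenylphosphonium bromide; 19 1-[(tert-butyldimethylsilyl)oxy]propan-2-one
Product: 21 (5Z)-7-[(tert-butyldimethylsilyl)oxy]-6-methylhept-5-enoic acid, via phosphorus ylide carboxylate 20 (not isolated)
Conditions: NaN(SiMe3)2 (2.1 equiv), THF, 0 °C; then 19, −78 → 23 °C; dilute HCl to pH 4 at 0 °C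
Reagents that add atoms: none
Why: Wittig olefination of an α-silyloxy methyl ketone with a non-stabilised, lithium-free ylide, a combination known to place the CH2O group cis to the ylide-derived chain, should give the trisubstituted Z-alkene (C8=C9 with C7 and C10 cis).

Step 13
Reactants: 21 (5Z)-7-[(tert-butyldimethylsilyl)oxy]-6-methylhept-5-enoic acid; 22 N-methylaniline
Product: 24 (5Z)-7-[(tert-butyldimethylsilyl)oxy]-N,6-dimethyl-N-phenylhept-5-enamide, via acid chloride 23 (not isolated)
Conditions: 1-chloro-N,N,2-trimethylprop-1-en-1-amine, CH2Cl2, 0 °C; then 22, pyridine, 0 → 23 °C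
Reagents that add atoms: none
Why: Amide formation through the acid chloride made under neutral conditions, so that the allylic silyl ether survives, followed by N-acylation of the weakly nucleophilic aniline.

Step 14
Reactants: 24 (5Z)-7-[(tert-butyldimethylsilyl)oxy]-N,6-dimethyl-N-phenylhept-5-enamide
Product: 25 (5Z)-7-hydroxy-N,6-dimethyl-N-phenylhept-5-enamide
Conditions: Bu4NF, THF, 0 °C
Reagents that add atoms: none
Why: Fluoride-mediated cleavage of the silyl ether; the tertiary amide and the alkene are unaffected.

Step 15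
Reactants: 25 (5Z)-7-hydroxy-N,6-dimethyl-N-phenylhept-5-enamide
Product: 26 (5Z)-7-bromo-N,6-dimethyl-N-phenylhept-5-enamide
Conditions: CBr4, PPh3, CH2Cl2, 0 °C; used without storage
Reagents that add atoms: carbon tetrabromide, BrC(Br)(Br)Br
Why: Appel bromination of the primary allylic alcohol by direct SN2 displacement keeps the Z-geometry, and immediate use avoids bromide-induced allylic isomerisation.

Step 16
Reactants: 17 {[(3S,6R)-6-ethenyl-3,11-dimethyl-7-methylidenedodec-10-en-1-yl]sulfonyl}benzene; 26 (5Z)-7-bromo-N,6-dimethyl-N-phenylhept-5-enamide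
Product: 28 (5Z,10S,13R)-13-ethenyl-N,6,10,18-tetramethyl-14-methylidene-N-phenyl-8-(phenylsulfonyl)nonadeca-5,17-dienamide (both epimers at the sulfone carbon), via lithiated sulfone 27 (not isolated)
Conditions: n-BuLi (1.05 equiv), THF, −78 °C; then 26, −78 → −40 °C
Reagents that add atoms: none
Why: SN2 alkylation of the α-sulfonyl carbanion by the reactive primary allylic bromide forms C6–C7 at −78 °C faster than proton transfer from, or addition to, the anilide; the uncontrolled stereocentre at C6 is removed in step 17.

Step 17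
Reactants: 28 (5Z,10S,13R)-13-ethenyl-N,6,10,18-tetramethyl-14-methylidene-N-phenyl-8-(phenylsulfonyl)nonadeca-5,17-dienamide
Product: 29 (5Z,10R,13R)-13-ethenyl-N,6,10,18-tetramethyl-14-methylidene-N-phenylnonadeca-5,17-dienamide
Conditions: Na(Hg), Na2HPO4, MeOH/THF, −20 → 0 °C
Reagents that add atoms: none
Why: Reductive desulfonylation by electron transfer from sodium amalgam in buffered methanol replaces C–S by C–H; the alkenes and the tertiary amide are inert under these conditions.

Step 18
Reactants: 29 (5Z,10R,13R)-13-ethenyl-N,6,10,18-tetramethyl-14-methylidene-N-phenylnonadeca-5,17-dienamide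
Product: 31 (5Z,10R,13R)-2-bromo-13-ethenyl-N,6,10,18-tetramethyl-14-methylidene-N-phenylnonadeca-5,17-dienamide (both C2 epimers; C2 is C12 of the ring), via lithium amide enolate 30 (not isolated)
Conditions: LiN(i-Pr)2, THF, −78 °C; then cannulated into N-bromosuccinimide, THF, −78 °C
Reagents that add atoms: N-bromosuccinimide, O=C1CCC(=O)N1Br
Why: α-Bromination of the amide enolate with an electrophilic bromine source gives both C12 epimers, which is all the stereoconvergent step 19 needs; inverse addition limits dibromination and the enolate outcompetes the alkenes for the brominating agent.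

Step 19
Reactants: 31 (5Z,10R,13R)-2-bromo-13-ethenyl-N,6,10,18-tetramethyl-14-methylidene-N-phenylnonadeca-5,17-dienamide
Product: 32 (1R,4Z,9R,12R)-N,5,9-trimethyl-12-(6-methylhepta-1,5-dien-2-yl)-N-phenylcyclotetradec-4-ene-1-carboxamide
Conditions: NiBr2·glyme (15 mol %), (4S,4′S)-2,2′-(propane-2,2-diyl)bis(4-phenyl-4,5-dihydro-1,3-oxazole) (18 mol %), (EtO)3SiH (2.5 equiv), K3PO4·H2O (2.5 equiv), N,N-dimethylacetamide, 23 °C; 31 added by syringe pump over 12 h (final 2 mM)
Reagents that add atoms: none
Why: Proposed new method: a chiral bis(oxazoline) nickel hydride, formed from the divalent nickel precatalyst and the silane, should insert the only monosubstituted alkene (C13=C14) anti-Markovnikov to give a primary C13–nickel bond, while bromine abstraction from either C12 epimer gives the same planar α-amido radical, which is captured at nickel and reductively eliminated to form C12–C13. The closest known reaction type is the intermolecular enantioconvergent nickel-hydride hydroalkylation of terminal alkenes with racemic α-bromo amides; its use to close a ring is new. The 14-membered ring closes end to end by this intramolecular sp3–sp3 coupling, with slow addition keeping the substrate dilute so that capture of the radical by the alkylnickel of the same chain beats coupling between chains. The new stereocentre C12 (R) is fixed by the chiral ligand on nickel at the bond-forming event, both epimers of 31 converging, and not by the remote C1 and C4 centres. The step needs insertion at the vinyl group only and no chain-walking: the 1,1-disubstituted and trisubstituted alkenes insert far more slowly, the C12 radical can reach C8=C9 only by disfavoured 4-exo or 5-endo closure, and the main residual risk is isomerisation through the doubly allylic C1–H.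

Step 20
Reactants: 32 (1R,4Z,9R,12R)-N,5,9-trimethyl-12-(6-methylhepta-1,5-dien-2-yl)-N-phenylcyclotetradec-4-ene-1-carboxamide
Product: 33 [(1R,4Z,9R,12R)-5,9-dimethyl-12-(6-methylhepta-1,5-dien-2-yl)cyclotetradec-4-en-1-yl]methanol
Conditions: BH3·NH3, LiN(i-Pr)2, THF, 0 °C (gives LiH2NBH3); then 32, 0 → 23 °C; aqueous HCl work-up
Reagents that add atoms: none
Why: Reduction of the hindered tertiary anilide to the primary alcohol with lithium amidotrihydroborate expels N-methylaniline, is known not to epimerise α-stereocentres, and leaves alkenes untouched.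

Step 21
Reactants: 33 [(1R,4Z,9R,12R)-5,9-dimethyl-12-(6-methylhepta-1,5-dien-2-yl)cyclotetradec-4-en-1-yl]methanol
Product: 34 (1R,4Z,9R,12R)-5,9-dimethyl-12-(6-methylhepta-1,5-dien-2-yl)cyclotetradec-4-ene-1-carbaldehyde
Conditions: Dess–Martin periodinane, NaHCO3, CH2Cl2, 0 → 23 °C; used at once
Reagents that add atoms: none
Why: Dess–Martin oxidation gives the aldehyde under buffered, non-enolising conditions, so C12 should not epimerise.

Step 22
Reactants: 34 (1R,4Z,9R,12R)-5,9-dimethyl-12-(6-methylhepta-1,5-dien-2-yl)cyclotetradec-4-ene-1-carbaldehyde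
Product: 35 (1R,4Z,9R,12R)-5,9-dimethyl-12-(6-methylhepta-1,5-dien-2-yl)cyclotetradec-4-ene-1-carboxylic acid (CNP0125479.1)
Conditions: NaClO2, NaH2PO4, 2-methylbut-2-ene (5, large excess), t-BuOH/H2O, 0 → 23 °C
Reagents that add atoms: sodium chlorite, [Na+].[O-]Cl=O
Why: Pinnick oxidation of the aldehyde to the acid; the excess 2-methylbut-2-ene scavenges HOCl so the three alkenes of the substrate are not chlorinated, and the mildly acidic medium does not epimerise C12.

## Compound list

1 | (R)-(−)-carvone | CC(=C)[C@@H]1CC=C(C)C(=O)C1 | starting material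
2 | (5R)-5-(3-chloroprop-1-en-2-yl)-2-methylcyclohex-2-en-1-one | ClCC(=C)[C@@H]1CC=C(C)C(=O)C1 | intermediate
3 | 2-allyl-4,4,5,5-tetramethyl-1,3,2-dioxaborolane | C=CCB1OC(C)(C)C(C)(C)O1 | starting material
4 | (5R)-5-(hexa-1,5-dien-2-yl)-2-methylcyclohex-2-en-1-one | C=CCCC(=C)[C@@H]1CC=C(C)C(=O)C1 | intermediate
5 | 2-methylbut-2-ene | CC=C(C)C | starting material
6 | (5R)-2-methyl-5-(6-methylhepta-1,5-dien-2-yl)cyclohex-2-en-1-one | CC(C)=CCCC(=C)[C@@H]1CC=C(C)C(=O)C1 | intermediate
7 | potassium dienolate of 6 (O–K on the former carbonyl carbon, not isolated) | CC(C)=CCCC(=C)[C@@H]1CC=C(C)C(O[K])=C1 | intermediate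
8 | (5S,6RS)-6-hydroxy-2-methyl-5-(6-methylhepta-1,5-dien-2-yl)cyclohex-2-en-1-one | CC(C)=CCCC(=C)[C@@H]1CC=C(C)C(=O)C1O | intermediate
9 | methyl (2Z,5S)-5-formyl-2,10-dimethyl-6-methylideneundeca-2,9-dienoate | COC(=O)/C(C)=C\C[C@H](C=O)C(=C)CCC=C(C)C | intermediate
10 | methyl (2Z,5R)-5-ethenyl-2,10-dimethyl-6-methylideneundeca-2,9-dienoate | COC(=O)/C(C)=C\C[C@H](C=C)C(=C)CCC=C(C)C | intermediate
11 | (2Z,5R)-5-ethenyl-2,10-dimethyl-6-methylideneundeca-2,9-dienoic acid | OC(=O)/C(C)=C\C[C@H](C=C)C(=C)CCC=C(C)C | intermediate
12 | (2S,5R)-5-ethenyl-2,10-dimethyl-6-methylideneundec-9-enoic acid | OC(=O)[C@@H](C)CC[C@H](C=C)C(=C)CCC=C(C)C | intermediate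
13 | (2S,5R)-5-ethenyl-2,10-dimethyl-6-methylideneundec-9-en-1-ol | OC[C@@H](C)CC[C@H](C=C)C(=C)CCC=C(C)C | intermediate
14 | (2S,5R)-5-ethenyl-1-iodo-2,10-dimethyl-6-methylideneundec-9-ene | IC[C@@H](C)CC[C@H](C=C)C(=C)CCC=C(C)C | intermediate
15 | methyl phenyl sulfone | CS(=O)(=O)c1ccccc1 | starting material
16 | (phenylsulfonyl)methyllithium (not isolated) | [Li]CS(=O)(=O)c1ccccc1 | intermediate
17 | {[(3S,6R)-6-ethenyl-3,11-dimethyl-7-methylidenedodec-10-en-1-yl]sulfonyl}benzene | O=S(=O)(CC[C@@H](C)CC[C@H](C=C)C(=C)CCC=C(C)C)c1ccccc1 | intermediate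
18 | (4-carboxybutyl)triphenylphosphonium bromide | OC(=O)CCCC[P+](c1ccccc1)(c1ccccc1)c1ccccc1.[Br-] | starting material
19 | 1-[(tert-butyldimethylsilyl)oxy]propan-2-one | CC(=O)CO[Si](C)(C)C(C)(C)C | starting material
20 | sodium 5-(triphenylphosphoranylidene)pentanoate (not isolated) | [Na+].[O-]C(=O)CCCC=P(c1ccccc1)(c1ccccc1)c1ccccc1 | intermediate
21 | (5Z)-7-[(tert-butyldimethylsilyl)oxy]-6-methylhept-5-enoic acid | OC(=O)CCC/C=C(/C)CO[Si](C)(C)C(C)(C)C | intermediate
22 | N-methylaniline | CNc1ccccc1 | starting material
23 | (5Z)-7-[(tert-butyldimethylsilyl)oxy]-6-methylhept-5-enoyl chloride (not isolated) | ClC(=O)CCC/C=C(/C)CO[Si](C)(C)C(C)(C)C | intermediate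
24 | (5Z)-7-[(tert-butyldimethylsilyl)oxy]-N,6-dimethyl-N-phenylhept-5-enamide | CN(c1ccccc1)C(=O)CCC/C=C(/C)CO[Si](C)(C)C(C)(C)C | intermediate
25 | (5Z)-7-hydroxy-N,6-dimethyl-N-phenylhept-5-enamide | CN(c1ccccc1)C(=O)CCC/C=C(/C)CO | intermediate
26 | (5Z)-7-bromo-N,6-dimethyl-N-phenylhept-5-enamide | CN(c1ccccc1)C(=O)CCC/C=C(/C)CBr | intermediate
27 | α-lithio derivative of sulfone 17 (not isolated) | [Li]C(C[C@@H](C)CC[C@H](C=C)C(=C)CCC=C(C)C)S(=O)(=O)c1ccccc1 | intermediate
28 | (5Z,10S,13R)-13-ethenyl-N,6,10,18-tetramethyl-14-methylidene-N-phenyl-8-(phenylsulfonyl)nonadeca-5,17-dienamide (C8 epimers) | CN(c1ccccc1)C(=O)CCC/C=C(/C)CC(C[C@@H](C)CC[C@H](C=C)C(=C)CCC=C(C)C)S(=O)(=O)c1ccccc1 | intermediate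
29 | (5Z,10R,13R)-13-ethenyl-N,6,10,18-tetramethyl-14-methylidene-N-phenylnonadeca-5,17-dienamide | C=C[C@@H](CC[C@H](C)CCC/C(C)=C\CCCC(=O)N(C)c1ccccc1)C(=C)CCC=C(C)C | intermediate
30 | lithium enolate of amide 29 (not isolated) | C=C[C@@H](CC[C@H](C)CCC/C(C)=C\CCC=C(O[Li])N(C)c1ccccc1)C(=C)CCC=C(C)C | intermediate
31 | (5Z,10R,13R)-2-bromo-13-ethenyl-N,6,10,18-tetramethyl-14-methylidene-N-phenylnonadeca-5,17-dienamide (C2 epimers; key-step precursor) | C=C[C@@H](CC[C@H](C)CCC/C(C)=C\CCC(Br)C(=O)N(C)c1ccccc1)C(=C)CCC=C(C)C | intermediate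
32 | (1R,4Z,9R,12R)-N,5,9-trimethyl-12-(6-methylhepta-1,5-dien-2-yl)-N-phenylcyclotetradec-4-ene-1-carboxamide | C=C(CCC=C(C)C)[C@@H]1CC[C@H](C)CCC/C(C)=C\CC[C@@H](C(=O)N(C)c2ccccc2)CC1 | intermediate
33 | [(1R,4Z,9R,12R)-5,9-dimethyl-12-(6-methylhepta-1,5-dien-2-yl)cyclotetradec-4-en-1-yl]methanol | C=C(CCC=C(C)C)[C@@H]1CC[C@H](C)CCC/C(C)=C\CC[C@@H](CO)CC1 | intermediate
34 | (1R,4Z,9R,12R)-5,9-dimethyl-12-(6-methylhepta-1,5-dien-2-yl)cyclotetradec-4-ene-1-carbaldehyde | C=C(CCC=C(C)C)[C@@H]1CC[C@H](C)CCC/C(C)=C\CC[C@@H](C=O)CC1 | intermediate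
35 | (1R,4Z,9R,12R)-5,9-dimethyl-12-(6-methylhepta-1,5-dien-2-yl)cyclotetradec-4-ene-1-carboxylic acid | C=C(CCC=C(C)C)[C@@H]1CC[C@H](C)CCC/C(C)=C\CC[C@@H](C(=O)O)CC1 | target

## Step count

Total step count: 22 (steps 1–11 and 16–22 on the carvone line, steps 12–15 for the Z-allylic bromide).
Longest linear sequence: 18 steps (1–11, then 16–22).

## Steps most likely to fail, with fallbacks

**1. Step 19 (macrocyclising hydroalkylation).** Coupling between chains may outrun ring closure. The C–Br bond may be reduced before capture. The nickel hydride may hydrogenate the vinyl group or walk it into conjugation through the doubly allylic C1–H. Ligand control at C12 may be weaker in the ring-forming transition state than in open-chain cases.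

The fallback swaps which bond closes the ring and uses only known reaction types. It sets out from amide 24 and sulfone 17 and comes back at macrocyclic anilide 32. Amide 24 would be α-brominated (LiN(i-Pr)2, then N-bromosuccinimide) to racemic (5Z)-2-bromo-7-[(tert-butyldimethylsilyl)oxy]-N,6-dimethyl-N-phenylhept-5-enamide F1. The established intermolecular enantioconvergent nickel-hydride hydroalkylation (same nickel salt, ligand, silane and base as step 19, at normal concentration) would join F1 to the vinyl group of 17. This gives the open-chain anilide with C12–C13 formed and C12 set, phenylsulfonyl on C6 and the silyl ether on C7, F2. Bu4NF would free the allylic alcohol F3, and CBr4/PPh3 would give the allylic bromide F4. LiN(i-Pr)2 (1 equiv) in dilute THF at −78 → −20 °C would deprotonate the sulfone CH2; the α-branched anilide C–H is shielded by allylic strain. The carbanion would close the ring at C6–C7 by intramolecular sulfone alkylation, a closure type well established for 14-membered carbocycles, to give the macrocyclic sulfone anilide F5. Na(Hg) in buffered methanol would then remove the sulfone to give 32.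

**2. Step 8 (asymmetric hydrogenation).** The vinyl group may be reduced or isomerised alongside the conjugated alkene. The catalyst may also discriminate poorly between the faces of this Z-configured acid.

The fallback replaces catalyst control by an auxiliary and a chemoselective hydride. It sets out from acid 11 and comes back at alcohol 13. Acid 11 would be activated as its mixed pivalic anhydride and used to acylate the lithium salt of (1S)-(−)-2,10-camphorsultam, giving the N-[(2Z,5R)-5-ethenyl-2,10-dimethyl-6-methylideneundeca-2,9-dienoyl] sultam F6. Conjugate reduction with LiBH(s-Bu)3 at −78 °C, which does not touch isolated alkenes, and kinetic protonation of the chelated enolate would give the saturated N-acyl sultam F7. Its two epimers at the methyl carbon are diastereomers and would be separated by crystallisation or chromatography; the antipodal sultam is used if it favours the wanted one. LiAlH4 would then cleave the auxiliary and deliver 13.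

**3. Step 6 (methylenation of aldehyde 9).** The α-branched, β,γ-unsaturated aldehyde may enolise, losing the C1 configuration or moving the alkene into conjugation, before or during methylenation.

The fallback is a two-stage Peterson olefination in which the sensitive centre stops being α to a carbonyl in the first, fast step. It sets out from aldehyde 9 and comes back at ester 10. Me3SiCH2MgCl with CeCl3 in THF at −78 °C would add to the aldehyde, cerium suppressing enolisation and the ester being untouched. This gives methyl (2Z,5S)-5-[1-hydroxy-2-(trimethylsilyl)ethyl]-2,10-dimethyl-6-methylideneundeca-2,9-dienoate F8 as a mixture of carbinol epimers. BF3·OEt2 in CH2Cl2 at 0 °C would then eliminate trimethylsilanol from either epimer to give 10.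

## Further compounds

F1 | step 19 | (5Z)-2-bromo-7-[(tert-butyldimethylsilyl)oxy]-N,6-dimethyl-N-phenylhept-5-enamide (racemic) | CN(c1ccccc1)C(=O)C(Br)CC/C=C(/C)CO[Si](C)(C)C(C)(C)C
F2 | step 19 | open-chain anilide with C12–C13 formed (C1, C4, C12 as in the target), phenylsulfonyl on C6, tert-butyldimethylsilyl ether on C7 | O=S(=O)(c1ccccc1)CC[C@@H](C)CC[C@H](CC[C@@H](CC/C=C(/C)CO[Si](C)(C)C(C)(C)C)C(=O)N(C)c1ccccc1)C(=C)CCC=C(C)C
F3 | step 19 | allylic alcohol from F2 (free OH on C7) | O=S(=O)(c1ccccc1)CC[C@@H](C)CC[C@H](CC[C@@H](CC/C=C(/C)CO)C(=O)N(C)c1ccccc1)C(=C)CCC=C(C)C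
F4 | step 19 | allylic bromide from F3 (Br on C7) | O=S(=O)(c1ccccc1)CC[C@@H](C)CC[C@H](CC[C@@H](CC/C=C(/C)CBr)C(=O)N(C)c1ccccc1)C(=C)CCC=C(C)C
F5 | step 19 | macrocyclic anilide 32 bearing phenylsulfonyl on C6 (C6 epimers) | C=C(CCC=C(C)C)[C@@H]1CC[C@H](C)CC(S(=O)(=O)c2ccccc2)C/C(C)=C\CC[C@@H](C(=O)N(C)c2ccccc2)CC1
F6 | step 8 | N-[(2Z,5R)-5-ethenyl-2,10-dimethyl-6-methylideneundeca-2,9-dienoyl]-(1S)-2,10-camphorsultam | CC1(C)[C@@H]2CC[C@]13CS(=O)(=O)N(C(=O)/C(C)=C\C[C@H](C=C)C(=C)CCC=C(C)C)[C@@H]3C2
F7 | step 8 | N-[(2S,5R)-5-ethenyl-2,10-dimethyl-6-methylideneundec-9-enoyl]-(1S)-2,10-camphorsultam | CC1(C)[C@@H]2CC[C@]13CS(=O)(=O)N(C(=O)[C@@H](C)CC[C@H](C=C)C(=C)CCC=C(C)C)[C@@H]3C2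
F8 | step 6 | methyl (2Z,5S)-5-[1-hydroxy-2-(trimethylsilyl)ethyl]-2,10-dimethyl-6-methylideneundeca-2,9-dienoate (carbinol epimers) | COC(=O)/C(C)=C\C[C@H](C(O)C[Si](C)(C)C)C(=C)CCC=C(C)C
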